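Ring A is disconnected across C1–C2 and C5–C6. Its C2–C5 segment (Br, Br, H, Br) is the diene of 2,3,5-tribromothiophene 1,1-dioxide, and the C1–C6 unit with both oxygens, the ring-B ether already in place, is the bis(trimethylsilyl) ketene acetal of (2-bromophenoxy)acetic acid. One inverse-electron-demand Diels–Alder reaction forms both bonds and closes ring A; loss of sulfur dioxide and trimethylsilanol then aromatises it to the silyl ether of the target, so the halogen pattern is bought, not made by bromination. Each precursor is one step from a commercial compound, and a mild hydrolysis finishes the synthesis.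

Key step: step 3

Remark (assumption): the target has no stereocentre and its diaryl ether axis rotates freely, so it is achiral and no enantioselective step is needed.

Ring A is numbered C1 (OH), C2 (Br), C3 (Br), C4 (H), C5 (Br), C6 (O-aryl); C2–C5 of the thiophene dioxide become C2–C5 of ring A. Diene, dienophile and silyl ether were checked atom by atom against this numbering and needed no structural correction.

Three choices keep the flanking steps safe:
- The peracid is generated from urea–hydrogen peroxide, not from concentrated peroxide.
- The silyl ester is enolised with LiHMDS, which leaves the aryl bromide alone.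
- Trimethylsilyl is kept on both acetal oxygens: it is the smallest silyl group, and either silyloxy group can leave to give the same arene.

Step 1
Reactants: 1 2,3,5-tribromothiophene
Product: 3 2,3,5-tribromothiophene 1,1-dioxide, via 2,3,5-tribromothiophene 1-oxide 2 (not isolated)
Conditions: urea·H2O2, (CF3CO)2O, CH2Cl2/MeCN, 0 °C → rt; cold aqueous wash without base, recrystallise
Reagents that add atoms: urea–hydrogen peroxide, OO.NC(N)=O (oxygen source); trifluoroperacetic acid, OOC(=O)C(F)(F)F (formed from it in the flask with trifluoroacetic anhydride, transfers both oxygens)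
Why: Trifluoroperacetic acid is electrophilic enough to oxidise the bromine-deactivated sulfur twice (peracid S-oxidation, thiophene → S-oxide → S,S-dioxide), and the bromines at both α-carbons should slow the [4+2] dimerisation that destroys less substituted thiophene oxides.

Step 2
Reactants: 4 (2-bromophenoxy)acetic acid
Product: 7 2-(2-bromophenoxy)-1,1-bis(trimethylsilyloxy)ethene, via trimethylsilyl (2-bromophenoxy)acetate 5 (not isolated), via lithium ester enolate 6 (not isolated)
Conditions: (i) (Me3Si)2NH, PhMe, 80 °C, evaporate; (ii) LiHMDS, THF, −78 °C, then Me3SiCl, −78 °C → rt; filter under Ar, strip volatiles in high vacuum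
Reagents that add atoms: hexamethyldisilazane, C[Si](C)(C)N[Si](C)(C)C; chlorotrimethylsilane, C[Si](C)(C)Cl
Why: Silylation of the acid with HMDS releases only ammonia, LiHMDS then removes the α-proton (acidified by the ester and the aryloxy group) without attacking the aryl bromide, and the lithium enolate is trapped on oxygen by chlorotrimethylsilane, the standard ester-enolate O-silylation route to ketene bis(trimethylsilyl) acetals as used for tris(trimethylsilyloxy)ethene.

Step 3
Reactants: 3 2,3,5-tribromothiophene 1,1-dioxide; 7 2-(2-bromophenoxy)-1,1-bis(trimethylsilyloxy)ethene (1.5 equiv)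
Product: 10 trimethyl[2,3,5-tribromo-6-(2-bromophenoxy)phenoxy]silane, via bridged sulfone cycloadduct 8 (not isolated), via bis(silyloxy)cyclohexadiene 9 (not isolated)
Conditions: dry PhMe, 0 °C → 80 °C, slow Ar sweep (−SO2, −Me3SiOH); evaporate, crude 10 taken on
Reagents that add atoms: none
Why: The electron-rich ketene acetal 7 (HOMO coefficient largest on the aryloxy-bearing CH) adds to the electron-poor diene of 3 in an asynchronous inverse-electron-demand Diels–Alder reaction in which the C5–C6 bond leads and the C1–C2 bond follows, so ring A is closed as a six-membered carbocycle by intermolecular [4+2] cycloaddition to give 8. Cheletropic extrusion of sulfur dioxide from the 7-thiabicyclo[2.2.1]heptene dioxide 8 gives diene 9, which can aromatise only by 1,2-elimination of trimethylsilanol (H from C6, one silyloxy group from C1), because C1 carries no hydrogen that could leave together with the aryloxy group. The closest known reaction type is the benzannulation of halogenated thiophene 1,1-dioxides by enol ethers, enamines or other electron-rich alkenes through the same cycloaddition, SO2-loss, elimination sequence. No stereocentre has to be controlled, since the sp3 centres of 8 and 9 are racemic and are erased on aromatisation, so endo/exo selectivity is irrelevant. The step needs one selectivity, the orientation CH(OAr)→C5 and C(OSiMe3)2→C2, and the substrate secures it because the leading bond forms at the α-carbon remote from the 3-bromine, the site at which nucleophiles add to 3-bromothiophene dioxides and the less hindered terminus (its neighbour C4 bears hydrogen), while the small trimethylsilyl groups keep the lagging bond to the more crowded C2 within reach.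

Step 4
Reactants: 10 trimethyl[2,3,5-tribromo-6-(2-bromophenoxy)phenoxy]silane
Product: 11 2,3,5-tribromo-6-(2-bromophenoxy)phenol (target)
Conditions: 1 M HCl, THF, rt
Reagents that add atoms: none
Why: Acid-catalysed hydrolysis of an aryl trimethylsilyl ether is fast because the electron-poor di-ortho-substituted phenol is a good leaving group on silicon, and the diaryl ether and the four C–Br bonds are inert to dilute acid at room temperature.

Compound list
1 | 2,3,5-tribromothiophene | Brc1cc(Br)c(Br)s1 | starting material
2 | 2,3,5-tribromothiophene 1-oxide (racemic at sulfur) | O=S1C(Br)=C(Br)C=C1Br | intermediate (not isolated)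
3 | 2,3,5-tribromothiophene 1,1-dioxide | O=S1(=O)C(Br)=C(Br)C=C1Br | intermediate
4 | (2-bromophenoxy)acetic acid | OC(=O)COc1ccccc1Br | starting material
5 | trimethylsilyl (2-bromophenoxy)acetate | C[Si](C)(C)OC(=O)COc1ccccc1Br | intermediate (not isolated)
6 | lithium 2-(2-bromophenoxy)-1-(trimethylsilyloxy)ethen-1-olate (lithium ester enolate) | [Li]OC(O[Si](C)(C)C)=COc1ccccc1Br | intermediate (not isolated)
7 | 2-(2-bromophenoxy)-1,1-bis(trimethylsilyloxy)ethene | C[Si](C)(C)OC(O[Si](C)(C)C)=COc1ccccc1Br | intermediate
8 | 1,2,4-tribromo-5-(2-bromophenoxy)-6,6-bis(trimethylsilyloxy)-7-thiabicyclo[2.2.1]hept-2-ene 7,7-dioxide (racemic, endo/exo not defined) | BrC12C(Br)=CC(Br)(S1(=O)=O)C(Oc3ccccc3Br)C2(O[Si](C)(C)C)O[Si](C)(C)C | intermediate (not isolated)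
9 | 1,2,4-tribromo-5-(2-bromophenoxy)-6,6-bis(trimethylsilyloxy)cyclohexa-1,3-diene (racemic) | C[Si](C)(C)OC1(O[Si](C)(C)C)C(Br)=C(Br)C=C(Br)C1Oc1ccccc1Br | intermediate (not isolated)
10 | trimethyl[2,3,5-tribromo-6-(2-bromophenoxy)phenoxy]silane | C[Si](C)(C)Oc1c(Br)c(Br)cc(Br)c1Oc1ccccc1Br | intermediate
11 | 2,3,5-tribromo-6-(2-bromophenoxy)phenol | Oc1c(Br)c(Br)cc(Br)c1Oc1ccccc1Br | target

Total steps: 4. Longest linear sequence: 3 steps (1 → 3 → 10 → 11, or 4 → 7 → 10 → 11).

Steps most likely to fail

1. Step 3. Several processes may defeat it:
- The ketene acetal may add in the reverse orientation.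
- After the leading bond the dipolar intermediate may not close and may instead open the sulfone ring with loss of sulfinate and bromide.
- Bromine may be transferred from the sulfone to the silyl ketene acetal.
- Released silanol and sulfur dioxide may protodesilylate the dienophile before it reacts.

The fallback gives up the cycloaddition and fixes the orientation through the substitution pattern of a benzaldehyde, whose formyl group is the masked C1 hydroxyl. Neither 3 nor 7 enters it, so it sets out from no numbered compound but from commercial 2-bromo-6-fluorobenzaldehyde and 2-bromophenol, and it comes back to the route at 11. 2-Bromo-6-fluorobenzaldehyde is dibrominated with NBS in concentrated H2SO4; fluorine, bromine and the formyl group all direct to the two positions that are needed, which should give 2,3,5-tribromo-6-fluorobenzaldehyde F1. Nucleophilic aromatic substitution of the aldehyde-activated fluoride by 2-bromophenol (K2CO3, DMF, 60 °C) should give 2,3,5-tribromo-6-(2-bromophenoxy)benzaldehyde F2. Baeyer–Villiger oxidation with mCPBA in CH2Cl2, a known route from 2-aryloxybenzaldehydes to hydroxylated bromodiphenyl ethers, should give 2,3,5-tribromo-6-(2-bromophenoxy)phenyl formate F3. Methanolysis (K2CO3, MeOH) then releases 11.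

2. Step 1. The oxidation may stall at the S-oxide, which then dimerises, or the peracid may cleave the ring, or the electrophilic dioxide may decompose on work-up.

The fallback sets out from 1 and comes back at 3; it moves the oxidation to a thiophene whose sulfur is not deactivated and restores the α-bromines afterwards. Two successive α-selective bromine–lithium exchanges (n-BuLi, Et2O, −78 °C), each quenched with Me3SiCl, should lead through (3,5-dibromothiophen-2-yl)lithium F4, 3,5-dibromo-2-(trimethylsilyl)thiophene F5 and [4-bromo-5-(trimethylsilyl)thiophen-2-yl]lithium F6 to 3-bromo-2,5-bis(trimethylsilyl)thiophene F7. The 2-bromine, activated by its bromine neighbour, should exchange first. mCPBA in CH2Cl2 should oxidise this electron-rich thiophene through 3-bromo-2,5-bis(trimethylsilyl)thiophene 1-oxide F8 to 3-bromo-2,5-bis(trimethylsilyl)thiophene 1,1-dioxide F9. ipso-Bromodesilylation of both C–Si bonds with Br2/AgBF4 in CH2Cl2, known for 2,5-bis(trimethylsilyl)thiophene dioxide, then gives 3.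

3. Step 2. The enolate may lose silanolate to give a ketene, silylation may occur on carbon, or the bis(trimethylsilyl) acetal may hydrolyse during isolation.

The fallback sets out from 4 and comes back at 11; it replaces the fragile acetal by one that survives water and silica, at the price of more bulk at C1. 4 is silylated with TBSCl/imidazole in DMF to tert-butyldimethylsilyl (2-bromophenoxy)acetate F10. LiHMDS in THF/DMPU at −78 °C with TBSCl present should give, through lithium 2-(2-bromophenoxy)-1-(tert-butyldimethylsilyloxy)ethen-1-olate F11, 2-(2-bromophenoxy)-1,1-bis(tert-butyldimethylsilyloxy)ethene F12, isolated after aqueous work-up. Cycloaddition with 3 under the conditions of step 3 should pass through the bridged sulfone adduct F13 and the bis(tert-butyldimethylsilyloxy)cyclohexadiene F14 to tert-butyldimethyl[2,3,5-tribromo-6-(2-bromophenoxy)phenoxy]silane F15. TBAF in THF then gives 11.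

Further compounds
F1 | step 3 | 2,3,5-tribromo-6-fluorobenzaldehyde | O=Cc1c(F)c(Br)cc(Br)c1Br
F2 | step 3 | 2,3,5-tribromo-6-(2-bromophenoxy)benzaldehyde | O=Cc1c(Oc2ccccc2Br)c(Br)cc(Br)c1Br
F3 | step 3 | 2,3,5-tribromo-6-(2-bromophenoxy)phenyl formate | O=COc1c(Oc2ccccc2Br)c(Br)cc(Br)c1Br
F4 | step 1 | (3,5-dibromothiophen-2-yl)lithium | [Li]c1sc(Br)cc1Br
F5 | step 1 | 3,5-dibromo-2-(trimethylsilyl)thiophene | C[Si](C)(C)c1sc(Br)cc1Br
F6 | step 1 | [4-bromo-5-(trimethylsilyl)thiophen-2-yl]lithium | [Li]c1cc(Br)c(s1)[Si](C)(C)C
F7 | step 1 | 3-bromo-2,5-bis(trimethylsilyl)thiophene | C[Si](C)(C)c1cc(Br)c(s1)[Si](C)(C)C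
F8 | step 1 | 3-bromo-2,5-bis(trimethylsilyl)thiophene 1-oxide (racemic at sulfur) | C[Si](C)(C)C1=CC(Br)=C([Si](C)(C)C)S1=O
F9 | step 1 | 3-bromo-2,5-bis(trimethylsilyl)thiophene 1,1-dioxide | C[Si](C)(C)C1=CC(Br)=C([Si](C)(C)C)S1(=O)=O
F10 | step 2 | tert-butyldimethylsilyl (2-bromophenoxy)acetate | CC(C)(C)[Si](C)(C)OC(=O)COc1ccccc1Br
F11 | step 2 | lithium 2-(2-bromophenoxy)-1-(tert-butyldimethylsilyloxy)ethen-1-olate | [Li]OC(O[Si](C)(C)C(C)(C)C)=COc1ccccc1Br
F12 | step 2 | 2-(2-bromophenoxy)-1,1-bis(tert-butyldimethylsilyloxy)ethene | CC(C)(C)[Si](C)(C)OC(O[Si](C)(C)C(C)(C)C)=COc1ccccc1Br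
F13 | step 2 | 1,2,4-tribromo-5-(2-bromophenoxy)-6,6-bis(tert-butyldimethylsilyloxy)-7-thiabicyclo[2.2.1]hept-2-ene 7,7-dioxide (racemic, endo/exo not defined) | BrC12C(Br)=CC(Br)(S1(=O)=O)C(Oc3ccccc3Br)C2(O[Si](C)(C)C(C)(C)C)O[Si](C)(C)C(C)(C)C
F14 | step 2 | 1,2,4-tribromo-5-(2-bromophenoxy)-6,6-bis(tert-butyldimethylsilyloxy)cyclohexa-1,3-diene (racemic) | CC(C)(C)[Si](C)(C)OC1(O[Si](C)(C)C(C)(C)C)C(Br)=C(Br)C=C(Br)C1Oc1ccccc1Br
F15 | step 2 | tert-butyldimethyl[2,3,5-tribromo-6-(2-bromophenoxy)phenoxy]silane | CC(C)(C)[Si](C)(C)Oc1c(Br)c(Br)cc(Br)c1Oc1ccccc1Br
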